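The target is not what piles up in the two earlier runs. At 2.50 h the cedar run read 4 % of it against 15 % of isomer of the product, and the maple run read 6 % against 17 %. So you first reckon how much substrate has gone at all.

| flask | substrate | coupling partner | initiator | remark | time |
|---|---|---|---|---|---|
| cedar | 0.0067 M | 0.020 M | 0.52 mM | run made earlier |  |
| maple | 0.010 M | 0.020 M | 1 mM | run made earlier |  |
| north-west | 0.010 M | 0.0200 M | 0.52 mM |  | 4.0 h |
| north-east | 0.010 M | 0.0400 M | 0.52 mM |  | 4.0 h |
| south-west | 0.010 M | 0.0800 M | 0.52 mM |  | 4.0 h |

| run | time / h | target / % | substrate / % | isomer of the product / % | first chain carrier / % |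
|---|---|---|---|---|---|
| cedar | 0.500 | 4 | 93 | 4 | 0 |
| cedar | 1.00 | 5 | 84 | 6 | 0 |
| cedar | 1.33 | 5 | 83 | 9 | 2 |
| cedar | 2.00 | 5 | 76 | 13 | 1 |
| cedar | 2.50 | 4 | 70 | 15 | 0 |
| maple | 0.200 | 1 | 96 | 1 | 0 |
| maple | 0.667 | 4 | 89 | 2 | 0 |
| maple | 1.00 | 5 | 86 | 3 | 0 |
| maple | 1.50 | 4 | 81 | 10 | 0 |
| maple | 2.50 | 6 | 70 | 17 | 0 |

(standard deviation of a reading: 1.5 percentage points)

1. which of these there is most of at the end, counted by the substrate in it, north-west (first chain carrier / substrate / isomer of the product / target)
2. which of these there is most of at the end, counted by the substrate in it, north-east (first chain carrier / substrate / isomer of the product / target)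
3. which of these there is most of at the end, counted by the substrate in it, south-west (first chain carrier / substrate / isomer of the product / target)
4. amount of the one of these that there is most of at the end, in percent of the substrate charged, north-west
5. amount of the one of these that there is most of at the end, in percent of the substrate charged, north-east
6. amount of the one of these that there is most of at the end, in percent of the substrate charged, south-west

Both runs had lost the same percentage by then, within the scatter. In concentration they differ: cedar lost 0.00201 M, maple 0.00300 M. Two readings fit that. Either the loss is first order in substrate and blind to initiator, or two changes cancel. A chain needs its initiator, so I take the second.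

If carriers end by meeting in pairs, their steady-state level follows the square root of c(initiator). The substrate loss then follows that level, whatever c(substrate) is: zero order in substrate.

That gives one useful number, the clearing time T: the time in which this steady loss would use up the substrate charged to north-west. Cedar, which has north-west's initiator, reads 12.4 h. Maple, brought over by the root of the c(initiator) ratio, reads 11.6 h. These are two different flasks, and their mean is 12.0 h.

So 4.0 h is a third of a clearing, and I expect 66.7 % substrate left in north-west. This ignores any decay of the initiator. Partner was never varied. Supposing first order in it, the count is 0.667 in north-east, leaving 33.3 %, and 1.33 in south-west, past one, so isomer of the product should lead in both.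

The forecast says substrate at 62 % in north-west, which is less than my figure, isomer of the product at 50 % in north-east, and isomer of the product at 72 % in south-west. On partner it reasons as I do: “I assume it speeds consumption, probably about first order in the propagation step”.

North-west ended with substrate leading at 72.4 %, north-east with substrate at 52.3 %, and south-west with isomer of the product at 64.1 %. In north-west, 41 % of the initiator was left at the end. Scale the count by the root of that: the mean of the root at start and end is 0.821, and T then leaves 72.6 % substrate, where I first said 66.7 %.

    target ⇌ isomer of the product (K = 24.0, k = 0.0300 min⁻¹)
    substrate + target ⇌ idle adduct, settled at all times (K = 36.0 L mol⁻¹)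
    coupling partner + first chain carrier ⇌ target + second chain carrier (K = 0.480, k = 64000 L mol⁻¹ min⁻¹)
    substrate + initiating radical → capped initiator + first chain carrier (k = 38000 L mol⁻¹ s⁻¹)
    2 first chain carrier → ended chains (k = 4.00 × 10⁸ L mol⁻¹ s⁻¹)
    initiator → 2 initiating radical (k = 0.00370 min⁻¹)
    substrate + second chain carrier → by-product + first chain carrier (k = 2.40 × 10⁵ L mol⁻¹ min⁻¹)

North-east lost 1.73 times north-west's share, so its clearing time is 6.94 h. The second flask is a neighbour: north-east with 0.0013 M of initiator, of which 41 % was left at the end. The root rule shortens the clearing time to 4.39 h, and with the same mean root that leaves 25.2 % substrate. The neighbour flask holds 24.4 % substrate, and 50.6 % isomer of the product leads.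

(The data come from a simulation with made-up constants.)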